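**Plan**
1. Retrosynthesis: the Z-enone comes from an ynone (C≡C to cis C=C); the chain ketone is cut at C(=O)–CH2 on the cyclopentane side (chromene aldehyde plus a cyclopentylmethyl metal); the chromene C3=C4 comes from a chroman; the arene is cut at C8a–C4a, C5–C6 and C6–C7.
2. Enabling feature: in the benzene ring C4a–C5–C6–C7–C8–C8a, O1 (on C8a) and the methoxy oxygen (on C6) are para, and O1 is bound to the quaternary C2. An alkoxy(alkenyl)carbene of chromium whose alkoxy group is a chiral tertiary alkynol can therefore deliver the benzene and dihydropyran rings in one benzannulation.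
3. West: (S)-linalool → tertiary hept-6-yn-3-ol → carbene complex → step 7 closes the benzene and pyran rings together → O-methylation → DDQ (C3=C4) → acetaldehyde side chain.
4. East: ring B of the meso bicyclic dione is kept as the cyclopentane; ring A is opened by ozonolysis of a silyl enol ether; the acid arm is degraded to CH2I and the aldehyde arm takes the alkyne.
5. Union: cyclopentylmethyl-cerium addition to the chromene aldehyde, desilylation, double oxidation, cis-semihydrogenation.
6. Stereochemistry: C2 comes from (S)-linalool (its C–O bond is never broken); both quaternary cyclopentane carbons come from one enantioselective deprotonation of the meso ketone; the Z-alkene comes from syn-hydrogenation.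

Key step: step 7

Assumption: (S)-(+)-linalool is bought in high enantiomeric purity; its carbinol carbon becomes C2 unchanged, so the purity at C2 is that of the linalool.
Assumption: the (R,R)-configured lithium amide is taken to give the enol ether enantiomer drawn in step 14; if the sense of deprotonation is opposite, the (S,S)-amide is used and nothing else changes.

Step 1
Reactants: 1 (S)-linalool
Product: 3 (S)-3,7-dimethyloct-6-ene-1,3-diol, via alkylborane 2 (not isolated)
Conditions: 9-BBN (2.2 equiv), THF, 0 °C to rt; then NaOH, H2O2, 0 °C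
Reagents that add atoms: hydrogen peroxide, OO
Why: Hydroboration–oxidation with the bulky borane 9-BBN should add anti-Markovnikov to the monosubstituted vinyl group only, leaving the trisubstituted alkene and the carbinol stereocentre untouched.

Step 2
Reactants: 3 (S)-3,7-dimethyloct-6-ene-1,3-diol
Product: 4 (S)-1-[(tert-butyldimethylsilyl)oxy]-3,7-dimethyloct-6-en-3-ol
Conditions: TBSCl, imidazole, CH2Cl2, 0 °C
Reagents that add atoms: tert-butyldimethylsilyl chloride, CC(C)(C)[Si](C)(C)Cl
Why: Silyl ether formation is selective for the primary hydroxyl because the tertiary one is too hindered for TBSCl.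

Step 3
Reactants: 4 (S)-1-[(tert-butyldimethylsilyl)oxy]-3,7-dimethyloct-6-en-3-ol
Product: 6 (5S)-5-{2-[(tert-butyldimethylsilyl)oxy]ethyl}-5-methyloxolan-2-ol (both anomers), via secondary ozonide 5 (not isolated)
Conditions: O3, CH2Cl2, −78 °C; then Me2S, −78 °C to rt
Reagents that add atoms: ozone, [O-][O+]=O
Why: Ozonolysis with reductive work-up cleaves the only C=C bond, and the γ-hydroxy aldehyde so formed should close at once to the five-membered lactol.

Step 4
Reactants: 6 (5S)-5-{2-[(tert-butyldimethylsilyl)oxy]ethyl}-5-methyloxolan-2-ol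
Product: 7 (3S)-1-[(tert-butyldimethylsilyl)oxy]-3-methylhept-6-yn-3-ol
Conditions: dimethyl (1-diazo-2-oxopropyl)phosphonate, K2CO3, MeOH, rt
Reagents that add atoms: dimethyl (1-diazo-2-oxopropyl)phosphonate, CC(=O)C(=[N+]=[N-])P(=O)(OC)OC
Why: Ohira–Bestmann alkynylation (Seyferth–Gilbert homologation) acts on the open hydroxy aldehyde in equilibrium with the lactol, under mild base that the silyl ether and the free tertiary alcohol tolerate.

Step 5
Reactants: 8 2-bromopropene; 9 chromium hexacarbonyl Cr(CO)6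
Product: 12 tetramethylammonium acylchromate Me4N[(CO)5Cr=C(O)C(CH3)=CH2], via isopropenyllithium 10 (not isolated), via lithium acylchromate 11 (not isolated)
Conditions: t-BuLi (2 equiv), Et2O, −78 °C; Cr(CO)6, Et2O, 0 °C to rt; then Me4NBr, H2O
Reagents that add atoms: tetramethylammonium bromide, C[N+](C)(C)C.[Br-]
Why: Fischer acylmetalate synthesis: bromine–lithium exchange gives isopropenyllithium, which adds to a CO ligand of zerovalent chromium, and cation exchange gives the storable ammonium salt.

Step 6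
Reactants: 12 tetramethylammonium acylchromate; 7 (3S)-1-[(tert-butyldimethylsilyl)oxy]-3-methylhept-6-yn-3-ol
Product: 14 pentacarbonyl[{[(3S)-1-(tert-butyldimethylsilyloxy)-3-methylhept-6-yn-3-yl]oxy}(prop-1-en-2-yl)methylidene]chromium, via acetoxycarbene complex 13 (not isolated)
Conditions: AcBr (1 equiv), CH2Cl2, −40 °C; then 7 (0.4 equiv), −40 to −15 °C; cold filtration through silica (hexane) under Ar
Reagents that add atoms: none
Why: Proposed new method: O-acetylation of acylchromate 12 gives acetoxycarbene 13, whose carbene carbon behaves like the carbonyl carbon of a mixed anhydride and exchanges acetate for an alcohol by addition–elimination, a reaction type established for primary and hindered secondary alcohols (acyloxy–alkoxy exchange on Fischer carbene complexes), and the tertiary hydroxyl of 7 should follow the same path more slowly, which is answered by an excess of 13, high concentration, long reaction below −15 °C and acid-free isolation, while the carbinol C–O bond is not broken so that the configuration is retained.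

Step 7
Reactants: 14 pentacarbonyl[{[(3S)-1-(tert-butyldimethylsilyloxy)-3-methylhept-6-yn-3-yl]oxy}(prop-1-en-2-yl)methylidene]chromium
Product: 16 (S)-2-{2-[(tert-butyldimethylsilyl)oxy]ethyl}-2,8-dimethylchroman-6-ol, via tricarbonylchromium arene complex 15 (not isolated)
Conditions: THF (0.005 M), 55 °C, Ar, dark; then air, Et2O, rt
Reagents that add atoms: none
Why: Thermal loss of one cis CO from 14 opens a site for the tethered alkyne, which inserts into the Cr=C bond to form C8a–C4a and a vinylcarbene; CO insertion then gives a chromium-bound dienylketene (C5–C6), whose six-electron electrocyclisation forms C6–C7 and tautomerises to the phenol, held first as the Cr(CO)3 complex 15 and released in air. The closest known reaction type is the intramolecular Dötz benzannulation of alkenyl- or aryl(alkynyloxy)carbene complexes of chromium. The dihydropyran ring closes in the alkyne-insertion step in a 6-exo-dig sense across the O1–C2–C3–C4 tether, and the benzene ring closes by the electrocyclisation of the dienylketene. No stereocentre is formed, and C2 keeps the linalool configuration because its C–O bond is never broken. The step needs the substituted alkyne carbon next to the carbene carbon (against the intermolecular preference) and CO insertion instead of cyclopentannulation: the four-atom tether enforces the first, the alkenyl carbene in THF at moderate temperature favours the second, and high dilution under neutral conditions suppresses oligomerisation and ionisation of the tertiary ether.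

Step 8
Reactants: 16 (S)-2-{2-[(tert-butyldimethylsilyl)oxy]ethyl}-2,8-dimethylchroman-6-ol
Product: 17 (S)-tert-butyl[2-(6-methoxy-2,8-dimethylchroman-2-yl)ethoxy]dimethylsilane
Conditions: MeI, K2CO3, acetone, 50 °C
Reagents that add atoms: iodomethane, CI
Why: Williamson O-methylation of the phenol proceeds under conditions inert to the silyl ether and the tertiary alkyl aryl ether.

Step 9
Reactants: 17 (S)-tert-butyl[2-(6-methoxy-2,8-dimethylchroman-2-yl)ethoxy]dimethylsilane
Product: 18 (R)-tert-butyl[2-(6-methoxy-2,8-dimethyl-2H-chromen-2-yl)ethoxy]dimethylsilane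
Conditions: DDQ, benzene, 80 °C
Reagents that add atoms: none
Why: DDQ dehydrogenation: hydride abstraction from benzylic C4 is assisted by the ortho ring oxygen O1 and proton loss from C3 gives the 2H-chromene, while C2 carries no hydrogen and cannot be affected (the descriptor changes only by priority).

Step 10
Reactants: 18 (R)-tert-butyl[2-(6-methoxy-2,8-dimethyl-2H-chromen-2-yl)ethoxy]dimethylsilane
Product: 19 (R)-2-(6-methoxy-2,8-dimethyl-2H-chromen-2-yl)ethanol
Conditions: TBAF, THF, 0 °C to rt
Reagents that add atoms: none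
Why: Fluoride-induced desilylation frees the primary alcohol without touching the chromene.

Step 11
Reactants: 19 (R)-2-(6-methoxy-2,8-dimethyl-2H-chromen-2-yl)ethanol
Product: 20 (R)-2-(6-methoxy-2,8-dimethyl-2H-chromen-2-yl)acetaldehyde
Conditions: nPr4N[RuO4] (cat.), NMO, 4 Å MS, CH2Cl2, rt
Reagents that add atoms: none
Why: Ley oxidation (catalytic perruthenate with NMO) stops at the aldehyde under neutral conditions, avoiding any base that could eliminate the β-aryloxide.

Step 12
Reactants: 21 cis-1,5-dimethylbicyclo[3.3.0]octane-3,7-dione (meso)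
Product: 22 cis-1,5-dimethylbicyclo[3.3.0]octane-3,7-dione mono(2,2-dimethylpropane-1,3-diyl) ketal
Conditions: 2,2-dimethylpropane-1,3-diol (1 equiv), p-TsOH (cat.), benzene, reflux (Dean–Stark)
Reagents that add atoms: 2,2-dimethylpropane-1,3-diol, OCC(C)(C)CO
Why: Acid-catalysed ketalisation with one equivalent of diol masks one of the two equivalent carbonyls, and because it is reversible the recovered dione and bisketal can be recycled.

Step 13
Reactants: 22 cis-1,5-dimethylbicyclo[3.3.0]octane-3,7-dione mono(2,2-dimethylpropane-1,3-diyl) ketal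
Product: 25 cis-1,5-dimethylbicyclo[3.3.0]octan-3-one (meso), via hydrazone 23 (not isolated), via deoxygenated ketal 24 (not isolated)
Conditions: N2H4·H2O, KOH, diethylene glycol, 130 to 200 °C; then 1 M HCl, THF, rt
Reagents that add atoms: water, O
Why: Wolff–Kishner reduction removes the free carbonyl while the ketal is inert to hot base, and aqueous acid then releases the other ketone to give a meso cyclopentanone with two enantiotopic α-methylene groups.

Step 14
Reactants: 25 cis-1,5-dimethylbicyclo[3.3.0]octan-3-one (meso)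
Product: 27 (1R,5S)-1,5-dimethyl-3-(trimethylsilyloxy)bicyclo[3.3.0]oct-2-ene, via lithium enolate 26 (not isolated)
Conditions: (R,R)-bis(1-phenylethyl)amine, n-BuLi, LiCl, TMSCl (in situ quench), THF, −100 °C
Reagents that add atoms: chlorotrimethylsilane, C[Si](C)(C)Cl
Why: Enantioselective deprotonation of a meso ketone by a C2-symmetric chiral lithium amide with internal silyl quench, a known desymmetrisation of cis-bicyclo[3.3.0]octan-3-ones, differentiates the two enantiotopic α-CH2 groups and thereby fixes both quaternary stereocentres at once.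

Step 15
Reactants: 27 (1R,5S)-1,5-dimethyl-3-(trimethylsilyloxy)bicyclo[3.3.0]oct-2-ene
Product: 29 2-[(1S,2S)-2-formyl-1,2-dimethylcyclopentyl]acetic acid, via silyloxy ozonide 28 (not isolated)
Conditions: O3, CH2Cl2, −78 °C; then Me2S, −78 °C to rt; H2O
Reagents that add atoms: ozone, [O-][O+]=O
Why: Ozonolysis of the silyl enol ether opens ring A to an aldehyde on one quaternary carbon and an acetic acid arm on the other, and the aldehyde has no α-hydrogen so neither centre can epimerise (enantiomeric purity can be raised here by crystallising 29 as an amine salt).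

Step 16
Reactants: 29 2-[(1S,2S)-2-formyl-1,2-dimethylcyclopentyl]acetic acid
Product: 31 (1S,2R)-2-(iodomethyl)-1,2-dimethylcyclopentane-1-carbaldehyde, via thiohydroxamate ester 30 (not isolated)
Conditions: N-hydroxypyridine-2-thione, DCC, DMAP (cat.), CH2Cl2, rt, dark; then CHI3, benzene, hν (tungsten lamp), rt
Reagents that add atoms: iodoform, IC(I)I
Why: Barton decarboxylative iodination: the primary radical left after loss of CO2 is trapped by iodoform much faster than it could attack the aldehyde, and the quaternary stereocentres are not involved (the descriptor at the CH2I-bearing carbon changes only by priority).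

Step 17
Reactants: 31 (1S,2R)-2-(iodomethyl)-1,2-dimethylcyclopentane-1-carbaldehyde; 32 trimethyl[(2-methylbut-3-yn-2-yl)oxy]silane
Product: 35 triethyl({1-[(1S,2R)-2-(iodomethyl)-1,2-dimethylcyclopentyl]-4-methyl-4-[(trimethylsilyl)oxy]pent-2-yn-1-yl}oxy)silane (carbinol epimers), via lithium acetylide 33 (not isolated), via lithium alkoxide 34 (not isolated)
Conditions: 32, n-BuLi, THF, −78 °C; then 31, −78 °C; then TESOTf, −78 °C
Reagents that add atoms: triethylsilyl trifluoromethanesulfonate, CC[Si](CC)(CC)OS(=O)(=O)C(F)(F)F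
Why: 1,2-Addition of a lithium acetylide to the non-enolisable aldehyde is followed by silylation of the alkoxide at −78 °C before it can displace the neopentyl iodide, and the new carbinol centre is formed without control because step 19 turns it into a ketone.

Step 18
Reactants: 35 triethyl({1-[(1S,2R)-2-(iodomethyl)-1,2-dimethylcyclopentyl]-4-methyl-4-[(trimethylsilyl)oxy]pent-2-yn-1-yl}oxy)silane; 20 (R)-2-(6-methoxy-2,8-dimethyl-2H-chromen-2-yl)acetaldehyde
Product: 39 1-[(1S,2S)-2-{2-hydroxy-3-[(2R)-6-methoxy-2,8-dimethyl-2H-chromen-2-yl]propyl}-1,2-dimethylcyclopentyl]-4-methylpent-2-yne-1,4-diol (carbinol epimers), via alkyllithium 36 (not isolated), via alkylcerium dichloride 37 (not isolated), via bis-silyl ether adduct 38 (not isolated)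
Conditions: 35, t-BuLi (2.1 equiv), Et2O–pentane, −78 °C; CeCl3, THF, −78 °C; then 20, −78 °C; NH4Cl; then TBAF, THF, rt
Reagents that add atoms: none
Why: Iodine–lithium exchange gives a neopentyl-type alkyllithium with no β-hydrogen or β-leaving group, its organocerium derivative undergoes 1,2-addition to the enolisable aldehyde without deprotonating it (so the β-aryloxide is not eliminated), the new carbinol centre needs no control because it is oxidised next, and fluoride removes both silyl groups while no base-sensitive ketone is yet present.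

Step 19
Reactants: 39 1-[(1S,2S)-2-{2-hydroxy-3-[(2R)-6-methoxy-2,8-dimethyl-2H-chromen-2-yl]propyl}-1,2-dimethylcyclopentyl]-4-methylpent-2-yne-1,4-diol
Product: 40 1-[(1S,2S)-2-{3-[(2R)-6-methoxy-2,8-dimethyl-2H-chromen-2-yl]-2-oxopropyl}-1,2-dimethylcyclopentyl]-4-hydroxy-4-methylpent-2-yn-1-one
Conditions: Dess–Martin periodinane (3 equiv), CH2Cl2, 0 °C to rt
Reagents that add atoms: none
Why: Dess–Martin oxidation converts both secondary carbinols (chain and propargylic) into ketones under non-basic conditions and cannot touch the tertiary alcohol, which erases all uncontrolled carbinol centres.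

Step 20
Reactants: 40 1-[(1S,2S)-2-{3-[(2R)-6-methoxy-2,8-dimethyl-2H-chromen-2-yl]-2-oxopropyl}-1,2-dimethylcyclopentyl]-4-hydroxy-4-methylpent-2-yn-1-one
Product: 41 (2Z)-1-[(1S,2S)-2-{3-[(2R)-6-methoxy-2,8-dimethyl-2H-chromen-2-yl]-2-oxopropyl}-1,2-dimethylcyclopentyl]-4-hydroxy-4-methylpent-2-en-1-one (CNP0137762.2)
Conditions: H2 (1 atm), Pd/CaCO3 poisoned with Pb(OAc)2, quinoline, EtOAc, 0 °C
Reagents that add atoms: none
Why: Semihydrogenation on the poisoned palladium catalyst adds H2 syn to the alkyne to give the Z-enone and should spare the chromene alkene and both ketones.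

**Compound list**
1 | (S)-linalool | CC(C)=CCC[C@@](C)(C=C)O | starting material
2 | B-alkyl-9-borabicyclo[3.3.1]nonane adduct of 1 | CC(C)=CCC[C@@](C)(CCB1C2CCCC1CCC2)O | intermediate
3 | (S)-3,7-dimethyloct-6-ene-1,3-diol | CC(C)=CCC[C@@](C)(CCO)O | intermediate
4 | (S)-1-[(tert-butyldimethylsilyl)oxy]-3,7-dimethyloct-6-en-3-ol | CC(C)=CCC[C@@](C)(CCO[Si](C)(C)C(C)(C)C)O | intermediate
5 | secondary ozonide of 4 | CC1(C)OOC(CC[C@@](C)(CCO[Si](C)(C)C(C)(C)C)O)O1 | intermediate
6 | (5S)-5-{2-[(tert-butyldimethylsilyl)oxy]ethyl}-5-methyloxolan-2-ol (both anomers) | OC1CC[C@@](C)(CCO[Si](C)(C)C(C)(C)C)O1 | intermediate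
7 | (3S)-1-[(tert-butyldimethylsilyl)oxy]-3-methylhept-6-yn-3-ol | C#CCC[C@@](C)(CCO[Si](C)(C)C(C)(C)C)O | intermediate
8 | 2-bromopropene | C=C(C)Br | starting material
9 | chromium hexacarbonyl Cr(CO)6 | [Cr].[C-]#[O+].[C-]#[O+].[C-]#[O+].[C-]#[O+].[C-]#[O+].[C-]#[O+] | starting material
10 | isopropenyllithium | [Li]C(C)=C | intermediate
11 | lithium pentacarbonyl(2-methyl-1-oxidoprop-2-en-1-ylidene)chromate | C=C(C)C([O-])=[Cr](=C=O)(=C=O)(=C=O)(=C=O)=C=O.[Li+] | intermediate
12 | tetramethylammonium pentacarbonyl(2-methyl-1-oxidoprop-2-en-1-ylidene)chromate | C=C(C)C([O-])=[Cr](=C=O)(=C=O)(=C=O)(=C=O)=C=O.C[N+](C)(C)C | intermediate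
13 | pentacarbonyl[acetoxy(prop-1-en-2-yl)methylidene]chromium | C=C(C)C(OC(C)=O)=[Cr](=C=O)(=C=O)(=C=O)(=C=O)=C=O | intermediate
14 | pentacarbonyl[{[(3S)-1-(tert-butyldimethylsilyloxy)-3-methylhept-6-yn-3-yl]oxy}(prop-1-en-2-yl)methylidene]chromium | C=C(C)C(=[Cr](=C=O)(=C=O)(=C=O)(=C=O)=C=O)O[C@](C)(CCO[Si](C)(C)C(C)(C)C)CCC#C | intermediate
15 | tricarbonyl(η6-arene)chromium complex of 16 (η6 bonding not drawn) | Oc1cc(C)c2c(c1)CC[C@@](C)(CCO[Si](C)(C)C(C)(C)C)O2.[Cr].[C-]#[O+].[C-]#[O+].[C-]#[O+] | intermediate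
16 | (S)-2-{2-[(tert-butyldimethylsilyl)oxy]ethyl}-2,8-dimethylchroman-6-ol | Oc1cc(C)c2c(c1)CC[C@@](C)(CCO[Si](C)(C)C(C)(C)C)O2 | intermediate
17 | (S)-tert-butyl[2-(6-methoxy-2,8-dimethylchroman-2-yl)ethoxy]dimethylsilane | COc1cc(C)c2c(c1)CC[C@@](C)(CCO[Si](C)(C)C(C)(C)C)O2 | intermediate
18 | (R)-tert-butyl[2-(6-methoxy-2,8-dimethyl-2H-chromen-2-yl)ethoxy]dimethylsilane | COc1cc(C)c2c(c1)C=C[C@@](C)(CCO[Si](C)(C)C(C)(C)C)O2 | intermediate
19 | (R)-2-(6-methoxy-2,8-dimethyl-2H-chromen-2-yl)ethanol | COc1cc(C)c2c(c1)C=C[C@@](C)(CCO)O2 | intermediate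
20 | (R)-2-(6-methoxy-2,8-dimethyl-2H-chromen-2-yl)acetaldehyde | COc1cc(C)c2c(c1)C=C[C@@](C)(CC=O)O2 | intermediate
21 | cis-1,5-dimethylbicyclo[3.3.0]octane-3,7-dione (meso) | C[C@@]12CC(=O)C[C@]1(C)CC(=O)C2 | starting material
22 | cis-1,5-dimethylbicyclo[3.3.0]octane-3,7-dione mono(2,2-dimethylpropane-1,3-diyl) ketal | C[C@@]12CC(=O)C[C@]1(C)CC3(OCC(C)(C)CO3)C2 | intermediate
23 | hydrazone of 22 | C[C@@]12CC(=NN)C[C@]1(C)CC3(OCC(C)(C)CO3)C2 | intermediate
24 | cis-1,5-dimethylbicyclo[3.3.0]octan-3-one 2,2-dimethylpropane-1,3-diyl ketal | C[C@@]12CCC[C@]1(C)CC3(OCC(C)(C)CO3)C2 | intermediate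
25 | cis-1,5-dimethylbicyclo[3.3.0]octan-3-one (meso) | C[C@@]12CCC[C@]1(C)CC(=O)C2 | intermediate
26 | lithium (1R,5S)-1,5-dimethylbicyclo[3.3.0]oct-2-en-3-olate | [Li]OC1=C[C@@]2(C)CCC[C@@]2(C)C1 | intermediate
27 | (1R,5S)-1,5-dimethyl-3-(trimethylsilyloxy)bicyclo[3.3.0]oct-2-ene | C[Si](C)(C)OC1=C[C@@]2(C)CCC[C@@]2(C)C1 | intermediate
28 | secondary ozonide of 27 | C[Si](C)(C)OC14OOC(O4)[C@@]2(C)CCC[C@@]2(C)C1 | intermediate
29 | 2-[(1S,2S)-2-formyl-1,2-dimethylcyclopentyl]acetic acid | OC(=O)C[C@]1(C)CCC[C@]1(C)C=O | intermediate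
30 | 2-thioxopyridin-1(2H)-yl 2-[(1S,2S)-2-formyl-1,2-dimethylcyclopentyl]acetate | S=C2C=CC=CN2OC(=O)C[C@]1(C)CCC[C@]1(C)C=O | intermediate
31 | (1S,2R)-2-(iodomethyl)-1,2-dimethylcyclopentane-1-carbaldehyde | IC[C@]1(C)CCC[C@]1(C)C=O | intermediate
32 | trimethyl[(2-methylbut-3-yn-2-yl)oxy]silane | C#CC(C)(C)O[Si](C)(C)C | starting material
33 | lithium acetylide of 32 | [Li]C#CC(C)(C)O[Si](C)(C)C | intermediate
34 | lithium 1-[(1S,2R)-2-(iodomethyl)-1,2-dimethylcyclopentyl]-4-methyl-4-[(trimethylsilyl)oxy]pent-2-yn-1-olate | IC[C@]1(C)CCC[C@]1(C)C(O[Li])C#CC(C)(C)O[Si](C)(C)C | intermediate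
35 | triethyl({1-[(1S,2R)-2-(iodomethyl)-1,2-dimethylcyclopentyl]-4-methyl-4-[(trimethylsilyl)oxy]pent-2-yn-1-yl}oxy)silane (carbinol epimers) | IC[C@]1(C)CCC[C@]1(C)C(O[Si](CC)(CC)CC)C#CC(C)(C)O[Si](C)(C)C | intermediate
36 | alkyllithium from 35 (CH2Li in place of CH2I) | [Li]C[C@]1(C)CCC[C@]1(C)C(O[Si](CC)(CC)CC)C#CC(C)(C)O[Si](C)(C)C | intermediate
37 | alkylcerium dichloride from 36 (CH2CeCl2) | Cl[Ce](Cl)C[C@]1(C)CCC[C@]1(C)C(O[Si](CC)(CC)CC)C#CC(C)(C)O[Si](C)(C)C | intermediate
38 | adduct of 37 and 20 with the chain carbinol free and the propargylic and tertiary hydroxyls as triethylsilyl and trimethylsilyl ethers | COc1cc(C)c2c(c1)C=C[C@@](C)(CC(O)C[C@]1(C)CCC[C@]1(C)C(O[Si](CC)(CC)CC)C#CC(C)(C)O[Si](C)(C)C)O2 | intermediate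
39 | 1-[(1S,2S)-2-{2-hydroxy-3-[(2R)-6-methoxy-2,8-dimethyl-2H-chromen-2-yl]propyl}-1,2-dimethylcyclopentyl]-4-methylpent-2-yne-1,4-diol (carbinol epimers) | COc1cc(C)c2c(c1)C=C[C@@](C)(CC(O)C[C@]1(C)CCC[C@]1(C)C(O)C#CC(C)(C)O)O2 | intermediate
40 | 1-[(1S,2S)-2-{3-[(2R)-6-methoxy-2,8-dimethyl-2H-chromen-2-yl]-2-oxopropyl}-1,2-dimethylcyclopentyl]-4-hydroxy-4-methylpent-2-yn-1-one | COc1cc(C)c2c(c1)C=C[C@@](C)(CC(=O)C[C@]1(C)CCC[C@]1(C)C(=O)C#CC(C)(C)O)O2 | intermediate
41 | (2Z)-1-[(1S,2S)-2-{3-[(2R)-6-methoxy-2,8-dimethyl-2H-chromen-2-yl]-2-oxopropyl}-1,2-dimethylcyclopentyl]-4-hydroxy-4-methylpent-2-en-1-one (CNP0137762.2) | COc1cc(C)c2c(c1)C=C[C@@](C)(CC(=O)C[C@]1(C)CCC[C@]1(C)C(=O)/C=C\C(C)(C)O)O2 | target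

**Totals**
Total step count: 20. Longest linear sequence: 13 steps (1–4, 6–11, 18–20, from (S)-linalool); the cyclopentane branch (steps 12–17) and the acylchromate (step 5) converge on it.

**Steps most likely to fail**

Step 6 (new method). The hindered tertiary hydroxyl may add to the acetoxycarbene more slowly than that species decomposes, or the newly formed tertiary C–O bond may ionise, with elimination and loss of the stereocentre. The fallback uses known chemistry only, sets out from lactol 6 and returns at chroman 17, bypassing steps 4–8. Visible-light alkoxy-radical β-fragmentation of the lactol (PhI(OAc)2, I2, cyclohexane) excises the anomeric carbon as a formate and should give (3R)-5-[(tert-butyldimethylsilyl)oxy]-1-iodo-3-methylpentan-3-yl formate F1. Separately, commercial 4-methoxy-2-methylaniline is iodinated (ICl, AcOH) to 2-iodo-4-methoxy-6-methylaniline F2, diazotised (NaNO2, HBr) to 2-iodo-4-methoxy-6-methylbenzenediazonium bromide F3 and converted by the Sandmeyer reaction (CuBr) into 2-bromo-1-iodo-5-methoxy-3-methylbenzene F4. Zinc insertion into F1 (Zn, LiCl, THF) gives {(3R)-5-[(tert-butyldimethylsilyl)oxy]-3-(formyloxy)-3-methylpentyl}zinc iodide F5, and Negishi coupling at the C–I bond of F4 (PdCl2(dppf)) gives (3S)-1-(2-bromo-5-methoxy-3-methylphenyl)-5-[(tert-butyldimethylsilyl)oxy]-3-methylpentan-3-yl formate F6. Methanolysis (K2CO3, MeOH) frees (3S)-1-(2-bromo-5-methoxy-3-methylphenyl)-5-[(tert-butyldimethylsilyl)oxy]-3-methylpentan-3-ol F7. Palladium-catalysed intramolecular aryl etherification (Pd(OAc)2, 2-(di-tert-butylphosphino)-1,1'-binaphthyl, Cs2CO3, toluene, 80 °C) then closes the pyran with the C2–O bond intact to give 17.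

Step 7. On warming, the tertiary alkyl group may be lost from the carbene oxygen by ionisation, or the vinylcarbene may close without CO insertion. The fallback sets out from alkynol 7 and returns at chroman 17; it keeps the carbene–alkyne–CO construction of the arene but avoids a tertiary alkoxy carbene. (E)-1-Bromopropene is lithiated (t-BuLi) to (E)-prop-1-enyllithium F8, which with Cr(CO)6 9 gives lithium pentacarbonyl[(2E)-1-oxidobut-2-en-1-ylidene]chromate F9 and, after O-methylation (Me3OBF4), pentacarbonyl[(2E)-1-methoxybut-2-en-1-ylidene]chromium F10. Intermolecular Dötz benzannulation of F10 with the free alkynol 7 (THF, 50 °C) places the alkyl chain next to the new hydroxyl; it gives first the tricarbonyl(η6-arene)chromium complex F11 and, after exposure to air, 2-{(3S)-5-[(tert-butyldimethylsilyl)oxy]-3-hydroxy-3-methylpentyl}-4-methoxy-6-methylphenol F12. The phenol alone is sulfonylated (PhNTf2, Et3N) to 2-{(3S)-5-[(tert-butyldimethylsilyl)oxy]-3-hydroxy-3-methylpentyl}-4-methoxy-6-methylphenyl trifluoromethanesulfonate F13. This is exchanged to the bromo alcohol F7 (Pd2(dba)3, t-BuBrettPhos, KBr) and closed by the etherification described above to give 17, whose methoxy group is already in place.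

Step 20. The conjugated ynone may be over-reduced, or the Z-enone may isomerise to E on the catalyst. The fallback sets out from triol 39 and ends at 41. The alkyne is semihydrogenated first, while no conjugated carbonyl is present (H2, Pd/CaCO3 poisoned with Pb(OAc)2, quinoline), to give (2Z)-1-[(1S,2S)-2-{2-hydroxy-3-[(2R)-6-methoxy-2,8-dimethyl-2H-chromen-2-yl]propyl}-1,2-dimethylcyclopentyl]-4-methylpent-2-ene-1,4-diol F14. Dess–Martin oxidation of both secondary carbinols then gives 41 directly.

Further compounds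
F1 | step 6 | (3R)-5-[(tert-butyldimethylsilyl)oxy]-1-iodo-3-methylpentan-3-yl formate | ICC[C@@](C)(CCO[Si](C)(C)C(C)(C)C)OC=O
F2 | step 6 | 2-iodo-4-methoxy-6-methylaniline | COc1cc(C)c(N)c(I)c1
F3 | step 6 | 2-iodo-4-methoxy-6-methylbenzenediazonium bromide | COc1cc(C)c([N+]#N)c(I)c1.[Br-]
F4 | step 6 | 2-bromo-1-iodo-5-methoxy-3-methylbenzene | COc1cc(C)c(Br)c(I)c1
F5 | step 6 | {(3R)-5-[(tert-butyldimethylsilyl)oxy]-3-(formyloxy)-3-methylpentyl}zinc iodide | I[Zn]CC[C@@](C)(CCO[Si](C)(C)C(C)(C)C)OC=O
F6 | step 6 | (3S)-1-(2-bromo-5-methoxy-3-methylphenyl)-5-[(tert-butyldimethylsilyl)oxy]-3-methylpentan-3-yl formate | COc1cc(C)c(Br)c(CC[C@@](C)(CCO[Si](C)(C)C(C)(C)C)OC=O)c1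
F7 | step 6 | (3S)-1-(2-bromo-5-methoxy-3-methylphenyl)-5-[(tert-butyldimethylsilyl)oxy]-3-methylpentan-3-ol | COc1cc(C)c(Br)c(CC[C@@](C)(CCO[Si](C)(C)C(C)(C)C)O)c1
F8 | step 7 | (E)-prop-1-enyllithium | [Li]/C=C/C
F9 | step 7 | lithium pentacarbonyl[(2E)-1-oxidobut-2-en-1-ylidene]chromate | C/C=C/C([O-])=[Cr](=C=O)(=C=O)(=C=O)(=C=O)=C=O.[Li+]
F10 | step 7 | pentacarbonyl[(2E)-1-methoxybut-2-en-1-ylidene]chromium | C/C=C/C(OC)=[Cr](=C=O)(=C=O)(=C=O)(=C=O)=C=O
F11 | step 7 | tricarbonyl(η6-arene)chromium complex of F12 (η6 bonding not drawn) | COc1cc(C)c(O)c(CC[C@@](C)(CCO[Si](C)(C)C(C)(C)C)O)c1.[Cr].[C-]#[O+].[C-]#[O+].[C-]#[O+]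
F12 | step 7 | 2-{(3S)-5-[(tert-butyldimethylsilyl)oxy]-3-hydroxy-3-methylpentyl}-4-methoxy-6-methylphenol | COc1cc(C)c(O)c(CC[C@@](C)(CCO[Si](C)(C)C(C)(C)C)O)c1
F13 | step 7 | 2-{(3S)-5-[(tert-butyldimethylsilyl)oxy]-3-hydroxy-3-methylpentyl}-4-methoxy-6-methylphenyl trifluoromethanesulfonate | COc1cc(C)c(OS(=O)(=O)C(F)(F)F)c(CC[C@@](C)(CCO[Si](C)(C)C(C)(C)C)O)c1
F14 | step 20 | (2Z)-1-[(1S,2S)-2-{2-hydroxy-3-[(2R)-6-methoxy-2,8-dimethyl-2H-chromen-2-yl]propyl}-1,2-dimethylcyclopentyl]-4-methylpent-2-ene-1,4-diol | COc1cc(C)c2c(c1)C=C[C@@](C)(CC(O)C[C@]1(C)CCC[C@]1(C)C(O)/C=C\C(C)(C)O)O2
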